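**Retrosynthetic overview**

1. Target 22 ← triacid 21 ← tetra-O-methyl trimethyl ester 20 (Me3SnOH for the three esters, then BBr3 for the four aryl methyl ethers). Rings A, C and D are bought; only ring B is made.
2. Ring B is closed last through the C1–C2 bond. The strategy rests on the free 4'-OH of ring C standing para to C1, so that C1 can become the electrophilic terminus of a para-quinone methide, and on C2 being the acidic CH2 of an (E)-benzylidenesuccinate on ring A, held cis to C4a across C3=C4.
3. The cyclisation substrate 18 (diarylmethyl acetate with free 4'-OH) comes from the C1–C8a bond: addition of ring A boronate 5 to ring C aldehyde 15, then acetylation and buffered desilylation.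
4. Boronate 5: Stobbe condensation of 1 with 2, esterification, Miyaura borylation. Aldehyde 15: copper-catalysed O-vinylation of 4-O-allyl protocatechualdehyde 12 with the (E)-alpha-bromocinnamate 10 (from 9 by a trifluoroethyl phosphonate olefination), then exchange of allyl for TIPS.

Key step: step 14

Assumption: the sense of induction of the ammonium salt in step 14 cannot be derived for this new substrate; the pseudo-enantiomer that proves to favour the (1R,2S) product is the one used.
Remark: the (E)-enol ether (ring D cis to its ester) is taken to be the less stable geometry, so every compound from 10 onward is kept from strong light and strong protic acid.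

**Route**

Step 1
Reactants: 1 2-bromo-4,5-dimethoxybenzaldehyde; 2 dimethyl succinate
Product: 3 (E)-4-(2-bromo-4,5-dimethoxyphenyl)-3-(methoxycarbonyl)but-3-enoic acid
Conditions: NaOMe, MeOH, reflux; then aq HCl
Reagents that add atoms: none
Why: Stobbe condensation: aldol addition of the succinate enolate to the non-enolisable aldehyde followed by irreversible alkoxide-driven elimination should give the half-ester as the (E)-isomer, in which ring A is cis to the CH2CO2H arm.

Step 2
Reactants: 3 (E)-4-(2-bromo-4,5-dimethoxyphenyl)-3-(methoxycarbonyl)but-3-enoic acid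
Product: 4 dimethyl (E)-2-(2-bromo-4,5-dimethoxybenzylidene)succinate
Conditions: MeOH, cat. H2SO4, reflux
Reagents that add atoms: methanol, CO
Why: Fischer esterification of the free acid; the alkene already has its thermodynamic geometry and should not change under acid.

Step 3
Reactants: 4 dimethyl (E)-2-(2-bromo-4,5-dimethoxybenzylidene)succinate
Product: 5 dimethyl (E)-2-[4,5-dimethoxy-2-(4,4,5,5-tetramethyl-1,3,2-dioxaborolan-2-yl)benzylidene]succinate
Conditions: B2pin2, Pd(dppf)Cl2 (5 mol%), KOAc, 1,4-dioxane, 90 °C
Reagents that add atoms: bis(pinacolato)diboron, CC1(C)OB(OC1(C)C)B1OC(C)(C)C(C)(C)O1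
Why: Miyaura borylation (oxidative addition of the aryl bromide to zerovalent palladium, acetate-assisted transmetalation from boron); KOAc is too weak to deprotonate the succinate CH2 or to cleave the esters.

Step 4
Reactants: 6 methyl 2-[bis(2,2,2-trifluoroethoxy)phosphoryl]acetate
Product: 7 methyl 2,2-dibromo-2-[bis(2,2,2-trifluoroethoxy)phosphoryl]acetate
Conditions: Br2, aq NaOH, 0 °C
Reagents that add atoms: bromine, BrBr
Why: Hypobromite bromination of the doubly activated CH2 is driven to the dibromide, which avoids the mono/di mixtures of a direct monobromination.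

Step 5
Reactants: 7 methyl 2,2-dibromo-2-[bis(2,2,2-trifluoroethoxy)phosphoryl]acetate
Product: 8 methyl 2-bromo-2-[bis(2,2,2-trifluoroethoxy)phosphoryl]acetate (racemic)
Conditions: SnCl2·2H2O, EtOH/H2O, 0 °C
Reagents that add atoms: none
Why: Halophilic reduction by divalent tin removes one bromine from the geminal dibromide, which is much more easily reduced than the monobromide, and the carbanion is protonated by the medium.

Step 6
Reactants: 8 methyl 2-bromo-2-[bis(2,2,2-trifluoroethoxy)phosphoryl]acetate; 9 3,4-dimethoxybenzaldehyde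
Product: 10 methyl (E)-2-bromo-3-(3,4-dimethoxyphenyl)prop-2-enoate
Conditions: KOt-Bu, 18-crown-6, THF, −78 °C
Reagents that add atoms: none
Why: Horner–Wadsworth–Emmons olefination of the Still–Gennari type: the trifluoroethyl phosphonate eliminates under kinetic control and should place ring D cis to the ester, which is the (E)-alpha-bromoacrylate.

Step 7
Reactants: 11 3,4-dihydroxybenzaldehyde
Product: 12 4-(allyloxy)-3-hydroxybenzaldehyde
Conditions: allyl bromide (1.1 equiv), NaHCO3, NaI (cat.), DMF, 40 °C
Reagents that add atoms: allyl bromide, C=CCBr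
Why: Williamson etherification under weak base: only the more acidic 4-OH (para to the aldehyde) is ionised, so alkylation should occur there and leave the 3-OH free.

Step 8
Reactants: 12 4-(allyloxy)-3-hydroxybenzaldehyde; 10 methyl (E)-2-bromo-3-(3,4-dimethoxyphenyl)prop-2-enoate
Product: 13 methyl (E)-2-[2-(allyloxy)-5-formylphenoxy]-3-(3,4-dimethoxyphenyl)prop-2-enoate
Conditions: CuI (10 mol%), N,N-dimethylglycine hydrochloride (30 mol%), Cs2CO3, 1,4-dioxane, 90 °C
Reagents that add atoms: none
Why: Ullmann-type copper-catalysed C–O coupling of a vinyl bromide with a phenol, which should go with retention of alkene geometry; in the (E)-bromide H and Br are cis so anti-elimination to the alkyne is closed, and the allyl group on the 4-oxygen cannot migrate to the neighbouring phenoxide as a silyl group would.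

Step 9
Reactants: 13 methyl (E)-2-[2-(allyloxy)-5-formylphenoxy]-3-(3,4-dimethoxyphenyl)prop-2-enoate
Product: 14 methyl (E)-3-(3,4-dimethoxyphenyl)-2-(5-formyl-2-hydroxyphenoxy)prop-2-enoate
Conditions: Pd(PPh3)4 (5 mol%), morpholine, THF, rt
Reagents that add atoms: none
Why: Tsuji–Trost deallylation: zerovalent palladium ionises the allyl aryl ether and morpholine traps the allyl fragment, while the vinyl C–O bond, the ester and the aldehyde are inert.

Step 10
Reactants: 14 methyl (E)-3-(3,4-dimethoxyphenyl)-2-(5-formyl-2-hydroxyphenoxy)prop-2-enoate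
Product: 15 methyl (E)-3-(3,4-dimethoxyphenyl)-2-[5-formyl-2-(triisopropylsilyloxy)phenoxy]prop-2-enoate
Conditions: TIPSCl, imidazole, DMF, rt
Reagents that add atoms: triisopropylsilyl chloride, CC(C)[Si](Cl)(C(C)C)C(C)C
Why: Silylation of the acidic phenol; TIPS is chosen because it should survive the aqueous phosphate of step 11 and can later be removed by buffered fluoride without base, acid or hydrogen.

Step 11
Reactants: 5 dimethyl (E)-2-[4,5-dimethoxy-2-(4,4,5,5-tetramethyl-1,3,2-dioxaborolan-2-yl)benzylidene]succinate; 15 methyl (E)-3-(3,4-dimethoxyphenyl)-2-[5-formyl-2-(triisopropylsilyloxy)phenoxy]prop-2-enoate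
Product: 16 dimethyl (E)-2-{2-[hydroxy(3-{[(E)-2-(3,4-dimethoxyphenyl)-1-(methoxycarbonyl)ethenyl]oxy}-4-(triisopropylsilyloxy)phenyl)methyl]-4,5-dimethoxybenzylidene}succinate (racemic at the carbinol carbon)
Conditions: [Rh(cod)Cl]2 (2.5 mol%), K3PO4, 1,4-dioxane/H2O (10:1), 60 °C
Reagents that add atoms: none
Why: Rhodium-catalysed 1,2-addition of an arylboron reagent to an aldehyde (transmetalation to monovalent rhodium, then insertion of the aldehyde C=O, which is far more reactive than the two hindered trisubstituted enoates); the new carbinol centre is racemic by intent because it becomes planar in step 14.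

Step 12
Reactants: 16 the racemic diarylmethanol
Product: 17 the racemic diarylmethyl acetate with 4'-O-TIPS (acetate of 16)
Conditions: Ac2O, Et3N, DMAP (cat.), CH2Cl2, 0 °C
Reagents that add atoms: acetic anhydride, CC(=O)OC(C)=O
Why: DMAP-catalysed acylation of the secondary benzylic alcohol; with the 4'-oxygen still silylated the acetate has no phenoxide to push it out and should be stable to isolation.

Step 13
Reactants: 17 the racemic diarylmethyl acetate with 4'-O-TIPS
Product: 18 dimethyl (E)-2-{2-[acetoxy(3-{[(E)-2-(3,4-dimethoxyphenyl)-1-(methoxycarbonyl)ethenyl]oxy}-4-hydroxyphenyl)methyl]-4,5-dimethoxybenzylidene}succinate (racemic)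
Conditions: Bu4NF (1.2 equiv), AcOH (2 equiv), THF, 0 °C; pH 7 work-up, used without chromatography
Reagents that add atoms: none
Why: Fluoride cleaves the Si–O bond while the acetic acid buffer protonates the phenoxide as it forms, so the benzylic acetate should not be expelled before step 14.

Step 14
Reactants: 18 the racemic diarylmethyl acetate with free 4'-OH
Product: 20 dimethyl (1R,2S)-1-(3-{[(E)-2-(3,4-dimethoxyphenyl)-1-(methoxycarbonyl)ethenyl]oxy}-4-hydroxyphenyl)-6,7-dimethoxy-1,2-dihydronaphthalene-2,3-dicarboxylate, via para-quinone methide 19 (not isolated)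
Conditions: N-(9-anthracenylmethyl)cinchonidinium or N-(9-anthracenylmethyl)cinchoninium chloride (10 mol%, the salt that delivers the (1R,2S) product), Cs2CO3 (3 equiv), toluene/CH2Cl2 (9:1), 0.02 M, −20 °C; then aq NH4Cl
Reagents that add atoms: none
Why: Proposed new method: Cs2CO3 deprotonates the 4'-OH of ring C, the phenoxide expels acetate from C1 to give the para-quinone methide 19, and the ammonium-paired enolate formed at C2 (an allylic CH2 alpha to an ester) adds to C1 in a 1,6-sense, which rearomatises ring C and leaves the free 4'-OH; the closest known reaction type is the phase-transfer-catalysed asymmetric 1,6-addition of malonates and related carbon acids to para-quinone methides, including those made in situ from para-hydroxybenzyl precursors, and what is new here is the intramolecular mono-ester enolate and a diaryl quinone methide without flanking tert-butyl groups. Ring B closes by 6-exo-trig attack on the exocyclic C1=C1' bond, which is possible because the (E)-alkene C3=C4 holds C2 and C4a cis. C1 is set by the catalyst, whose ammonium centre should pair with the enolate while its 9-OH hydrogen-bonds the quinone methide oxygen so that one face of planar C1 is exposed; C2 follows from the half-chair closure that puts ring C and the C2 ester trans, which is also the thermodynamic arrangement reachable by base equilibration of C2–H. The step needs ring closure at C2 to outrun intermolecular capture of 19, which the six-membered intramolecular closure at high dilution should secure, and it needs the enol ether side chain to stay passive, which its lack of an acidic C–H and its poor acceptor character should ensure.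

Step 15
Reactants: 20 the (1R,2S) tetra-O-methyl trimethyl ester
Product: 21 (1R,2S)-1-(3-{[(E)-1-carboxy-2-(3,4-dimethoxyphenyl)ethenyl]oxy}-4-hydroxyphenyl)-6,7-dimethoxy-1,2-dihydronaphthalene-2,3-dicarboxylic acid
Conditions: Me3SnOH (12 equiv), 1,2-dichloroethane, 80 °C, argon; then aq HCl
Reagents that add atoms: trimethyltin hydroxide, C[Sn](C)(C)O
Why: Trimethyltin hydroxide ester cleavage is near-neutral, so the three methyl esters should be hydrolysed without epimerising C2, moving the C3=C4 double bond or adding to the enol ether acrylate.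

Step 16
Reactants: 21 the (1R,2S) tetra-O-methyl triacid
Product: 22 (1R,2S)-1-(3-{[(E)-1-carboxy-2-(3,4-dihydroxyphenyl)ethenyl]oxy}-4-hydroxyphenyl)-6,7-dihydroxy-1,2-dihydronaphthalene-2,3-dicarboxylic acid (CNP0241205.1)
Conditions: BBr3 (12 equiv), CH2Cl2, −78 to 0 °C, argon; then ice-water
Reagents that add atoms: none
Why: Boron tribromide demethylation: bromide attacks the methyl carbon of each boron-complexed aryl methyl ether, whereas the aryl–O–vinyl linkage offers no sp3 carbon and should remain, and neither stereocentre is touched.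

**Compound list**

1 | 2-bromo-4,5-dimethoxybenzaldehyde | COc1cc(Br)c(C=O)cc1OC | starting material
2 | dimethyl succinate | COC(=O)CCC(=O)OC | starting material
3 | (E)-4-(2-bromo-4,5-dimethoxyphenyl)-3-(methoxycarbonyl)but-3-enoic acid | OC(=O)C/C(C(=O)OC)=C\c1cc(OC)c(OC)cc1Br | intermediate
4 | dimethyl (E)-2-(2-bromo-4,5-dimethoxybenzylidene)succinate | COC(=O)C/C(C(=O)OC)=C\c1cc(OC)c(OC)cc1Br | intermediate
5 | dimethyl (E)-2-[4,5-dimethoxy-2-(pinacolatoboryl)benzylidene]succinate | COC(=O)C/C(C(=O)OC)=C\c1cc(OC)c(OC)cc1B1OC(C)(C)C(C)(C)O1 | intermediate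
6 | methyl 2-[bis(2,2,2-trifluoroethoxy)phosphoryl]acetate | COC(=O)CP(=O)(OCC(F)(F)F)OCC(F)(F)F | starting material
7 | methyl 2,2-dibromo-2-[bis(2,2,2-trifluoroethoxy)phosphoryl]acetate | COC(=O)C(Br)(Br)P(=O)(OCC(F)(F)F)OCC(F)(F)F | intermediate
8 | methyl 2-bromo-2-[bis(2,2,2-trifluoroethoxy)phosphoryl]acetate (racemic) | COC(=O)C(Br)P(=O)(OCC(F)(F)F)OCC(F)(F)F | intermediate
9 | 3,4-dimethoxybenzaldehyde | COc1ccc(C=O)cc1OC | starting material
10 | methyl (E)-2-bromo-3-(3,4-dimethoxyphenyl)prop-2-enoate (Br trans to ring D) | Br/C(=C/c1ccc(OC)c(OC)c1)C(=O)OC | intermediate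
11 | 3,4-dihydroxybenzaldehyde | O=Cc1ccc(O)c(O)c1 | starting material
12 | 4-(allyloxy)-3-hydroxybenzaldehyde | C=CCOc1ccc(C=O)cc1O | intermediate
13 | methyl (E)-2-[2-(allyloxy)-5-formylphenoxy]-3-(3,4-dimethoxyphenyl)prop-2-enoate | O=Cc1ccc(OCC=C)c(O/C(=C/c2ccc(OC)c(OC)c2)C(=O)OC)c1 | intermediate
14 | methyl (E)-3-(3,4-dimethoxyphenyl)-2-(5-formyl-2-hydroxyphenoxy)prop-2-enoate | O=Cc1ccc(O)c(O/C(=C/c2ccc(OC)c(OC)c2)C(=O)OC)c1 | intermediate
15 | methyl (E)-3-(3,4-dimethoxyphenyl)-2-[5-formyl-2-(triisopropylsilyloxy)phenoxy]prop-2-enoate | O=Cc1ccc(O[Si](C(C)C)(C(C)C)C(C)C)c(O/C(=C/c2ccc(OC)c(OC)c2)C(=O)OC)c1 | intermediate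
16 | racemic diarylmethanol: ring A carries the (E)-benzylidenesuccinate, ring C the 4'-O-TIPS group and the (E)-enol ether | OC(c1ccc(O[Si](C(C)C)(C(C)C)C(C)C)c(O/C(=C/c2ccc(OC)c(OC)c2)C(=O)OC)c1)c1cc(OC)c(OC)cc1/C=C(\CC(=O)OC)C(=O)OC | intermediate
17 | racemic diarylmethyl acetate with 4'-O-TIPS | CC(=O)OC(c1ccc(O[Si](C(C)C)(C(C)C)C(C)C)c(O/C(=C/c2ccc(OC)c(OC)c2)C(=O)OC)c1)c1cc(OC)c(OC)cc1/C=C(\CC(=O)OC)C(=O)OC | intermediate
18 | racemic diarylmethyl acetate with free 4'-OH (cyclisation substrate) | CC(=O)OC(c1ccc(O)c(O/C(=C/c2ccc(OC)c(OC)c2)C(=O)OC)c1)c1cc(OC)c(OC)cc1/C=C(\CC(=O)OC)C(=O)OC | intermediate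
19 | para-quinone methide of ring C, exocyclic C1=C1' geometry not defined | O=C1C=CC(=Cc2cc(OC)c(OC)cc2/C=C(\CC(=O)OC)C(=O)OC)C=C1O/C(=C/c1ccc(OC)c(OC)c1)C(=O)OC | intermediate (not isolated)
20 | (1R,2S) tetra-O-methyl trimethyl ester with free 4'-OH | COC(=O)C1=Cc2cc(OC)c(OC)cc2[C@@H](c2ccc(O)c(O/C(=C/c3ccc(OC)c(OC)c3)C(=O)OC)c2)[C@@H]1C(=O)OC | intermediate
21 | (1R,2S) tetra-O-methyl triacid | O=C(O)C1=Cc2cc(OC)c(OC)cc2[C@@H](c2ccc(O)c(O/C(=C/c3ccc(OC)c(OC)c3)C(=O)O)c2)[C@@H]1C(=O)O | intermediate
22 | CNP0241205.1, (1R,2S), (E)-enol ether | O=C(O)C1=Cc2cc(O)c(O)cc2[C@@H](c2ccc(O)c(O/C(=C/c3ccc(O)c(O)c3)C(=O)O)c2)[C@@H]1C(=O)O | target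

**Step count and risks**

Total step count: 16. Longest linear sequence: 12 steps (steps 4, 5, 6, 8, 9, 10, 11, 12, 13, 14, 15, 16, from 6 to 22).

Steps most likely to fail:

Step 14. The ion-paired catalyst may fail to differentiate the two faces of C1; the two geometric forms of 19 may even prefer opposite faces, and an uncatalysed caesium enolate pathway may outrun the chiral one, so the closure would proceed with poor enantiofacial selectivity. The fallback sets out from 18 and comes back at 20. It gives up catalyst control and uses an ordinary amine-base 1,6-addition followed by resolution. DBU in MeCN at 0 °C should trigger the same loss of acetate and ring closure and, after equilibration at C2, give the racemic trans cyclisation product F1. Preparative HPLC on a chiral stationary phase (amylose tris(3,5-dimethylphenylcarbamate)) then separates the (1R,2S) enantiomer, which is 20.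

Step 11. The ortho-substituted arylboronate may protodeboronate, or the aryl–rhodium species may be intercepted by the neighbouring ester or an enoate before it meets the aldehyde; the TIPS ether para to the aldehyde may also be lost in the aqueous phosphate. The fallback sets out from 15 and comes back at 16. It forms the C1–C8a bond before the benzylidenesuccinate is present. Iodine–magnesium exchange of commercial 1-bromo-2-iodo-4,5-dimethoxybenzene with i-PrMgCl·LiCl (THF, −40 °C) gives (2-bromo-4,5-dimethoxyphenyl)magnesium chloride F6. This adds to the aldehyde of 15 at −40 °C, much faster than to the hindered ester, to give the racemic bromo carbinol F7. A Mizoroki–Heck reaction of F7 with dimethyl itaconate (Pd(OAc)2, P(o-tol)3, Et3N, DMF, 100 °C) should then install the (E)-benzylidenesuccinate and give 16.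

Step 8. Reversible conjugate addition of phenoxide under the hot basic copper conditions may erode the (E)-geometry of 10 or of 13, or the hindered alpha-bromoacrylate may not couple at all. The fallback sets out from 12 and comes back at 13. It builds the enol ether by olefination instead of C–O coupling. The aldehyde of 12 is masked with HC(OMe)3 and catalytic pyridinium p-toluenesulfonate in MeOH to give 2-(allyloxy)-5-(dimethoxymethyl)phenol F2. Diazo transfer to 6 (4-acetamidobenzenesulfonyl azide, DBU, MeCN) gives methyl 2-diazo-2-[bis(2,2,2-trifluoroethoxy)phosphoryl]acetate F3. Rh2(OAc)4-catalysed O–H insertion of the carbenoid from F3 into the phenol of F2 (toluene, 80 °C) gives the alpha-aryloxy phosphonoacetate F4. A Horner–Wadsworth–Emmons olefination of the Still–Gennari type between F4 and 9 (KN(SiMe3)2, 18-crown-6, THF, −78 °C) should give the (E)-enol ether dimethyl acetal F5 with ring D cis to the ester. Mild hydrolysis (pyridinium p-toluenesulfonate, acetone/H2O) returns aldehyde 13.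

**Further compounds**

F1 | step 14 | racemic trans tetra-O-methyl trimethyl ester with free 4'-OH (racemate of 20) | COC(=O)C1=Cc2cc(OC)c(OC)cc2C(c2ccc(O)c(O/C(=C/c3ccc(OC)c(OC)c3)C(=O)OC)c2)C1C(=O)OC
F2 | step 8 | 2-(allyloxy)-5-(dimethoxymethyl)phenol | C=CCOc1ccc(C(OC)OC)cc1O
F3 | step 8 | methyl 2-diazo-2-[bis(2,2,2-trifluoroethoxy)phosphoryl]acetate | COC(=O)C(=[N+]=[N-])P(=O)(OCC(F)(F)F)OCC(F)(F)F
F4 | step 8 | methyl 2-[2-(allyloxy)-5-(dimethoxymethyl)phenoxy]-2-[bis(2,2,2-trifluoroethoxy)phosphoryl]acetate (racemic) | COC(=O)C(Oc1cc(C(OC)OC)ccc1OCC=C)P(=O)(OCC(F)(F)F)OCC(F)(F)F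
F5 | step 8 | methyl (E)-2-[2-(allyloxy)-5-(dimethoxymethyl)phenoxy]-3-(3,4-dimethoxyphenyl)prop-2-enoate | COC(OC)c1ccc(OCC=C)c(O/C(=C/c2ccc(OC)c(OC)c2)C(=O)OC)c1
F6 | step 11 | (2-bromo-4,5-dimethoxyphenyl)magnesium chloride | COc1cc(Br)c([Mg]Cl)cc1OC
F7 | step 11 | racemic (2-bromo-4,5-dimethoxyphenyl)(3-{[(E)-2-(3,4-dimethoxyphenyl)-1-(methoxycarbonyl)ethenyl]oxy}-4-(triisopropylsilyloxy)phenyl)methanol | OC(c1ccc(O[Si](C(C)C)(C(C)C)C(C)C)c(O/C(=C/c2ccc(OC)c(OC)c2)C(=O)OC)c1)c1cc(OC)c(OC)cc1Br
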